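**Plan**

- Enabling feature: in the furanone ring, C2 carries O1, OH, the C3 ketone and the farnesyl C1' methylene. It is therefore a ring-closed aryl 1,2-dione, and a constitutional isomer of a 3-hydroxy-2-alkenylchroman-4-one in which O1 sits on C1' instead of C2.
- Retrosynthesis: cut O1–C2 of the hemiketal and rejoin O1 to C1' (six-membered pyranone); cut that O1–C bond again as an epoxide opening; cut the enone C=C as an aldol condensation, leading to 2',4'-dihydroxyacetophenone and (2E,6E)-farnesal.
- Forward: the C15 chain is joined to the bis-silylated acetophenone by aldol addition and dehydration, the enone is epoxidised, desilylation lets the 2'-phenol close the pyranone 6-endo, and an isomerase contracts it to the furanone.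
- Stereochemistry: farnesol supplies both E alkenes. Poly-L-leucine epoxidation sets the (2R,3R) centres of the chromanone, the configuration of the natural flavanonol substrates of the enzyme. Both centres are erased in the key step, where the enzyme alone sets the (2R) hemiketal centre.

Key step: step 7

Remark: the hemiketal carbon of the target can epimerise by ring–chain tautomerism with the open 1,2-dione; it is assumed that this is slow at neutral pH and low temperature, and that screening will find an enzyme variant that closes the ring to the (2R) isomer.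

**Route**

Step 1
Reactants: 1 2',4'-dihydroxyacetophenone
Product: 2 1-[2,4-bis(triisopropylsilyloxy)phenyl]ethan-1-one
Conditions: TIPSCl, imidazole, DMAP (cat.), DMF, 50 °C
Reagents that add atoms: chlorotriisopropylsilane, CC(C)[Si](Cl)(C(C)C)C(C)C
Why: Standard silyl ether formation on phenols; the chelated 2'-OH reacts more slowly, hence excess reagent, DMAP and warming, and the bulky silyl groups are chosen to survive the enolate and hydroperoxide steps yet fall to fluoride without acid.

Step 2
Reactants: 3 (2E,6E)-farnesol
Product: 4 (2E,6E)-farnesal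
Conditions: TEMPO (cat.), PhI(OAc)2, CH2Cl2, rt
Reagents that add atoms: none
Why: Oxoammonium-mediated (TEMPO/PhI(OAc)2) oxidation of a primary allylic alcohol should stop at the enal, leave the isolated trisubstituted alkenes alone and not isomerise the 2,3-double bond.

Step 3
Reactants: 2 1-[2,4-bis(triisopropylsilyloxy)phenyl]ethan-1-one; 4 (2E,6E)-farnesal
Product: 5 (4E,8E)-1-[2,4-bis(triisopropylsilyloxy)phenyl]-3-hydroxy-5,9,13-trimethyltetradeca-4,8,12-trien-1-one (racemic at C3)
Conditions: LiN(SiMe3)2, THF, −78 °C; then 4, −78 °C; AcOH quench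
Reagents that add atoms: none
Why: Directed aldol addition of a preformed lithium enolate, which at −78 °C should add 1,2 to the enal faster than it deprotonates the gamma position, so the E geometry is kept; the new carbinol centre forms as a racemate and is removed in step 4.

Step 4
Reactants: 5 (4E,8E)-1-[2,4-bis(triisopropylsilyloxy)phenyl]-3-hydroxy-5,9,13-trimethyltetradeca-4,8,12-trien-1-one
Product: 7 (2E,4E,8E)-1-[2,4-bis(triisopropylsilyloxy)phenyl]-5,9,13-trimethyltetradeca-2,4,8,12-tetraen-1-one, via mesylate 6 (not isolated)
Conditions: MsCl, Et3N, CH2Cl2, −20 °C to rt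
Reagents that add atoms: none
Why: Mesylation followed by E1cB elimination of the beta-mesyloxy ketone completes the aldol condensation and should give the thermodynamically preferred (2E)-enone, while the mild amine base leaves the 4E alkene and the silyl ethers untouched.

Step 5
Reactants: 7 (2E,4E,8E)-1-[2,4-bis(triisopropylsilyloxy)phenyl]-5,9,13-trimethyltetradeca-2,4,8,12-tetraen-1-one
Product: 8 [2,4-bis(triisopropylsilyloxy)phenyl]{(2R,3S)-3-[(1E,5E)-2,6,10-trimethylundeca-1,5,9-trien-1-yl]oxiran-2-yl}methanone
Conditions: poly-L-leucine (cat.), urea·H2O2, DBU, THF, rt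
Reagents that add atoms: hydrogen peroxide, used as its urea adduct, OO.NC(N)=O
Why: Juliá–Colonna epoxidation, a Weitz–Scheffer hydroperoxide addition to the enone hydrogen-bonded at the N-terminus of the peptide helix, which in chalcones and dienones oxidises only the alkene next to the carbonyl and with the L-polymer is expected by analogy to give the (2R,3S) epoxide; the trans relationship follows from the E-enone and the isolated alkenes are inert to the nucleophilic oxidant.

Step 6
Reactants: 8 [2,4-bis(triisopropylsilyloxy)phenyl]{(2R,3S)-3-[(1E,5E)-2,6,10-trimethylundeca-1,5,9-trien-1-yl]oxiran-2-yl}methanone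
Product: 10 (2R,3R)-3,7-dihydroxy-2-[(1E,5E)-2,6,10-trimethylundeca-1,5,9-trien-1-yl]chroman-4-one, via free epoxy ketone 9 (not isolated)
Conditions: Bu4NF, AcOH, THF, 0 °C to rt; pH 7 buffer work-up
Reagents that add atoms: none
Why: Fluoride desilylation followed by intramolecular epoxide opening, in which the freed 2'-phenol should attack the allylic epoxide carbon in a 6-endo-tet closure (the mode followed by 2'-hydroxychalcone epoxides without a 6'-substituent and further favoured by the adjacent alkene) with inversion, so the (2R,3S)-epoxide gives the (2R,3R)-trans-chromanone; acetic acid keeps the medium too weakly basic to enolise C3 of the product.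

Step 7
Reactants: 10 (2R,3R)-3,7-dihydroxy-2-[(1E,5E)-2,6,10-trimethylundeca-1,5,9-trien-1-yl]chroman-4-one
Product: 13 (2R)-2,6-dihydroxy-2-[(2E,6E)-3,7,11-trimethyldodeca-2,6,10-trien-1-yl]-1-benzofuran-3(2H)-one (the target), via ring-opened dienol 11 (not isolated), via open-chain 1,2-dione 12 (not isolated)
Conditions: bacterial chalcone isomerase of the flavanonol-isomerising class (recombinant, the variant chosen by screening for the (2R) hemiketal), KH2PO4/K2HPO4 buffer pH 7.0, DMSO (5% v/v), 30 °C, N2; EtOAc extraction at 4 °C
Reagents that add atoms: none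
Why: Proposed new method: an active-site general base removes H3 of 10, the C4 enolate expels the O1 phenoxide from the allylic C2 carbon (E1cB, the reverse of a 6-endo oxa-Michael closure) to give the alpha-hydroxy dienone 11, and protonation of this dienol at its alpha carbon, the former C2, gives the beta,gamma-unsaturated aryl 1,2-dione 12. The enzyme-held phenoxide then adds to the non-aryl carbonyl in a 5-exo-trig closure that forms O1–C2 and the furanone ring. The closest known reaction type is the ring contraction of 2-aryl-3-hydroxychroman-4-ones (flavanonols) to 2-benzyl-2-hydroxybenzofuran-3-ones by bacterial chalcone isomerases, which also proceeds under mild base without enzyme; a 2-alkenyl substrate has not been shown. The new C2 hemiketal centre is controlled by the active site, which must present one face of the C2 carbonyl to the phenoxide so that the (2R) isomer results, while both centres of 10 are destroyed on the way and cannot interfere. The step needs protonation at the alpha and not the gamma carbon of the dienol, which kinetic protonation of a dienol favours, and it needs the C2'=C3' alkene to stay out of conjugation, which hemiketal formation secures by removing the C2 carbonyl from further enolisation.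

**Compound list**

1 | 2',4'-dihydroxyacetophenone | CC(=O)c1ccc(O)cc1O | starting material
2 | 1-[2,4-bis(triisopropylsilyloxy)phenyl]ethan-1-one | CC(=O)c1ccc(O[Si](C(C)C)(C(C)C)C(C)C)cc1O[Si](C(C)C)(C(C)C)C(C)C | intermediate
3 | (2E,6E)-farnesol | CC(C)=CCC/C(C)=C/CC/C(C)=C/CO | starting material
4 | (2E,6E)-farnesal | CC(C)=CCC/C(C)=C/CC/C(C)=C/C=O | intermediate
5 | (4E,8E)-1-[2,4-bis(triisopropylsilyloxy)phenyl]-3-hydroxy-5,9,13-trimethyltetradeca-4,8,12-trien-1-one, racemic at C3 (centre left undefined) | CC(C)=CCC/C(C)=C/CC/C(C)=C/C(O)CC(=O)c1ccc(O[Si](C(C)C)(C(C)C)C(C)C)cc1O[Si](C(C)C)(C(C)C)C(C)C | intermediate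
6 | (4E,8E)-1-[2,4-bis(triisopropylsilyloxy)phenyl]-5,9,13-trimethyl-1-oxotetradeca-4,8,12-trien-3-yl methanesulfonate, racemic (centre left undefined) | CC(C)=CCC/C(C)=C/CC/C(C)=C/C(OS(C)(=O)=O)CC(=O)c1ccc(O[Si](C(C)C)(C(C)C)C(C)C)cc1O[Si](C(C)C)(C(C)C)C(C)C | intermediate
7 | (2E,4E,8E)-1-[2,4-bis(triisopropylsilyloxy)phenyl]-5,9,13-trimethyltetradeca-2,4,8,12-tetraen-1-one | CC(C)=CCC/C(C)=C/CC/C(C)=C/C=C/C(=O)c1ccc(O[Si](C(C)C)(C(C)C)C(C)C)cc1O[Si](C(C)C)(C(C)C)C(C)C | intermediate
8 | [2,4-bis(triisopropylsilyloxy)phenyl]{(2R,3S)-3-[(1E,5E)-2,6,10-trimethylundeca-1,5,9-trien-1-yl]oxiran-2-yl}methanone | CC(C)=CCC/C(C)=C/CC/C(C)=C/[C@@H]1O[C@H]1C(=O)c1ccc(O[Si](C(C)C)(C(C)C)C(C)C)cc1O[Si](C(C)C)(C(C)C)C(C)C | intermediate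
9 | (2,4-dihydroxyphenyl){(2R,3S)-3-[(1E,5E)-2,6,10-trimethylundeca-1,5,9-trien-1-yl]oxiran-2-yl}methanone | CC(C)=CCC/C(C)=C/CC/C(C)=C/[C@@H]1O[C@H]1C(=O)c1ccc(O)cc1O | intermediate
10 | (2R,3R)-3,7-dihydroxy-2-[(1E,5E)-2,6,10-trimethylundeca-1,5,9-trien-1-yl]chroman-4-one | CC(C)=CCC/C(C)=C/CC/C(C)=C/[C@H]1Oc2cc(O)ccc2C(=O)[C@@H]1O | intermediate
11 | (2Z,4E,8E)-1-(2,4-dihydroxyphenyl)-2-hydroxy-5,9,13-trimethyltetradeca-2,4,8,12-tetraen-1-one (enzyme-bound dienol, drawn with the 2Z geometry expected from opening of the trans-chromanone) | CC(C)=CCC/C(C)=C/CC/C(C)=C/C=C(\O)C(=O)c1ccc(O)cc1O | intermediate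
12 | (4E,8E)-1-(2,4-dihydroxyphenyl)-5,9,13-trimethyltetradeca-4,8,12-triene-1,2-dione | CC(C)=CCC/C(C)=C/CC/C(C)=C/CC(=O)C(=O)c1ccc(O)cc1O | intermediate
13 | (2R)-2,6-dihydroxy-2-[(2E,6E)-3,7,11-trimethyldodeca-2,6,10-trien-1-yl]-1-benzofuran-3(2H)-one | CC(C)=CCC/C(C)=C/CC/C(C)=C/C[C@@]1(O)Oc2cc(O)ccc2C1=O | target

**Step count and risks**

Total steps: 7. Longest linear sequence: 6 steps (1 → 2 → 5 → 7 → 8 → 10 → 13; the farnesol branch 3 → 4 joins at step 3 and is equally long).

Steps most likely to fail:

1. Step 7 (proposed new method). The enzyme may not bind or turn over a substrate that carries a long lipophilic alkenyl chain where its natural substrates carry an aryl ring. The dienol may be protonated at the gamma carbon, leading to the conjugated dione. The hemiketal may close without facial preference or lose its configuration by ring–chain tautomerism. Fallback with known chemistry: setting out from 10, the base-mediated ring contraction that flavanonols undergo without enzyme (NaHCO3 in degassed aqueous MeOH, gentle warming) should give racemic 2,6-dihydroxy-2-[(2E,6E)-farnesyl]-1-benzofuran-3(2H)-one F1. Separation of its enantiomers on a polysaccharide-based chiral stationary phase, with neutral eluent at low temperature, comes back to the route at 13.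

2. Step 6. The phenol may attack the epoxide carbon next to the carbonyl (5-exo) instead of the allylic one. The allylic C–O bond may ionise with loss of configuration. The product may begin to ring-open under the basic fluoride. Fallback: setting out from 7, removal of both silyl groups with Bu4NF/AcOH should give the free dienone (2E,4E,8E)-1-(2,4-dihydroxyphenyl)-5,9,13-trimethyltetradeca-2,4,8,12-tetraen-1-one F2. An Algar–Flynn–Oyamada oxidation stopped at the dihydro stage (H2O2, NaOH, MeOH, 0 °C, short reaction time) would then follow. There the pyranone is taken to close by conjugate addition of the phenoxide before the enolate is hydroxylated, so no choice between two epoxide carbons arises. This should give racemic trans-3,7-dihydroxy-2-[(1E,5E)-2,6,10-trimethylundeca-1,5,9-trien-1-yl]chroman-4-one F3. Preparative chiral-phase HPLC comes back to the route at 10.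

3. Step 5. Facial selectivity may be poor, or turnover slow, because the bulky ortho-silyloxy group twists the aryl ketone and hinders binding to the peptide. Silyl groups may be partly lost to hydroperoxide and DBU. Fallback: setting out from 7, uncatalysed Weitz–Scheffer epoxidation with anhydrous t-BuOOH and DBU in toluene should give racemic trans-[2,4-bis(triisopropylsilyloxy)phenyl]{3-[(1E,5E)-2,6,10-trimethylundeca-1,5,9-trien-1-yl]oxiran-2-yl}methanone F4. Resolution on a chiral stationary phase (preparative HPLC or SFC) comes back to the route at 8, so the configuration would come from separation instead of catalyst control.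

**Further compounds**

F1 | step 7 | racemic 2,6-dihydroxy-2-[(2E,6E)-3,7,11-trimethyldodeca-2,6,10-trien-1-yl]-1-benzofuran-3(2H)-one (centre left undefined) | CC(C)=CCC/C(C)=C/CC/C(C)=C/CC1(O)Oc2cc(O)ccc2C1=O
F2 | step 6 | (2E,4E,8E)-1-(2,4-dihydroxyphenyl)-5,9,13-trimethyltetradeca-2,4,8,12-tetraen-1-one | CC(C)=CCC/C(C)=C/CC/C(C)=C/C=C/C(=O)c1ccc(O)cc1O
F3 | step 6 | racemic trans-3,7-dihydroxy-2-[(1E,5E)-2,6,10-trimethylundeca-1,5,9-trien-1-yl]chroman-4-one (both enantiomers written) | CC(C)=CCC/C(C)=C/CC/C(C)=C/[C@H]1Oc2cc(O)ccc2C(=O)[C@@H]1O.CC(C)=CCC/C(C)=C/CC/C(C)=C/[C@@H]1Oc2cc(O)ccc2C(=O)[C@H]1O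
F4 | step 5 | racemic trans-[2,4-bis(triisopropylsilyloxy)phenyl]{3-[(1E,5E)-2,6,10-trimethylundeca-1,5,9-trien-1-yl]oxiran-2-yl}methanone (both enantiomers written) | CC(C)=CCC/C(C)=C/CC/C(C)=C/[C@@H]1O[C@H]1C(=O)c1ccc(O[Si](C(C)C)(C(C)C)C(C)C)cc1O[Si](C(C)C)(C(C)C)C(C)C.CC(C)=CCC/C(C)=C/CC/C(C)=C/[C@H]1O[C@@H]1C(=O)c1ccc(O[Si](C(C)C)(C(C)C)C(C)C)cc1O[Si](C(C)C)(C(C)C)C(C)C
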